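**Plan**

- Numbering: in each ring C1 is the ether carbon and C2 the hydroxylated carbon. Ring A (dibromo ring) carries Br at C4 and C6; ring B (tribromo ring) carries Br at C4', C5' and C6'. The enabling feature is that the bromines at C4, C6, C4' and C6' flank C5 and C5', the carbons para to the hydroxyls. An amino group at C5 and at C5' can therefore direct all four, and the nitrogen at C5' can afterwards be exchanged for the fifth bromine.
- Retrosynthesis: the two O-CH3 bonds are cut first (phenols masked as methyl ethers). Next come C5-H of ring A (from C5-N, hydrodediazoniation) and C5'-Br of ring B (from C5'-N, Sandmeyer). Then the four C-Br bonds ortho to nitrogen are cut together, then the amines go back to nitro groups, and last the diaryl ether C-O bond is cut.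
- Forward: Ullmann coupling of two nitroanisole building blocks, hydrogenation, fourfold amine-directed bromination, Sandmeyer bromination of one amine, reductive removal of the other, double O-demethylation.
- No ring is formed, since both benzene rings are bought. The target has no stereocentre, so no stereocontrol is required.

Key step: step 3

Assumption: the target SMILES carries no stereodescriptor, so the tetra-ortho-substituted diaryl ether axis is treated as freely rotating.

Step 1
Reactants: 1 2-methoxy-5-nitrophenol; 2 2-iodo-1-methoxy-4-nitrobenzene (2-iodo-4-nitroanisole)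
Product: 3 1,1'-oxybis(2-methoxy-5-nitrobenzene)
Conditions: CuI (10 mol%), picolinic acid (20 mol%), K3PO4 (2 equiv), DMSO, 100 °C
Reagents that add atoms: none
Why: Ullmann-type copper-catalysed diaryl ether synthesis, in which the phenoxide of 1 couples with the electron-poor aryl iodide 2 at monovalent copper bound to picolinate, a catalyst system established for partners that both carry an ortho substituent; each building block already holds its nitro group para to the methoxy group, so the positions of both nitrogens are fixed without any nitration.

Step 2
Reactants: 3 1,1'-oxybis(2-methoxy-5-nitrobenzene)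
Product: 4 3,3'-oxybis(4-methoxyaniline)
Conditions: H2 (1 atm), 10% Pd/C, EtOAc-MeOH, rt
Reagents that add atoms: none
Why: Heterogeneous catalytic hydrogenation of aromatic nitro groups is general, and it is placed before any bromine is introduced so that no carbon-halogen bond can be hydrogenolysed.

Step 3
Reactants: 4 3,3'-oxybis(4-methoxyaniline); 5 bromine
Product: 6 3,3'-oxybis(2,6-dibromo-4-methoxyaniline)
Conditions: Br2 (4.1 equiv, dropwise), NaOAc (4.5 equiv), AcOH, 10 °C to rt; aq Na2S2O3 quench
Reagents that add atoms: bromine 5, BrBr
Why: Electrophilic aromatic substitution occurs four times, twice on each ring: Br2 attacks a carbon ortho to an amino group, the arenium ion is stabilised by the nitrogen lone pair, and acetate removes the proton. The closest known reaction is the dibromination of 4-methoxyaniline to 2,6-dibromo-4-methoxyaniline with Br2 in acetic acid, itself a case of the exhaustive ortho bromination of para-substituted anilines. No ring is closed and no stereocentre is created. The step needs site selectivity, and the substrate provides it: C4 and C6 of each ring are ortho to nitrogen and also para and ortho to the ether oxygen, so the two donors reinforce each other there, while the carbon para to nitrogen is blocked by the methoxy group and C3 is meta to both nitrogen and the ether oxygen and is activated by the methoxy group alone. It also needs to stop at four bromines: each ring is deactivated once it carries two bromines and its amino group is flanked on both sides, so a slight excess of Br2 at low temperature should suffice, and the acetate buffer keeps the amines unprotonated and removes HBr, which limits oxidation of the electron-rich rings.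

Step 4
Reactants: 6 3,3'-oxybis(2,6-dibromo-4-methoxyaniline)
Product: 8 2,6-dibromo-4-methoxy-3-(2,3,4-tribromo-6-methoxyphenoxy)aniline, via mono-diazonium bromide 7 (not isolated)
Conditions: CuBr2 (1.2 equiv), tBuONO (0.9 equiv, added slowly), MeCN, 60 °C
Reagents that add atoms: copper dibromide CuBr2, Br[Cu]Br
Why: Sandmeyer bromination in its anhydrous alkyl nitrite/CuBr2 form, which suits weakly basic 2,6-dihaloanilines: the diazonium ion 7 loses N2 and takes bromine from copper at the very carbon that carried nitrogen, so the fifth bromine lands para to the future ring-B hydroxyl with no regiochemical choice; the two amines of 6 are equivalent and independent, so the mono-reaction is statistical, which is why the nitrite is kept short and fed slowly into the hot copper solution and why 8 is separated by chromatography from unreacted 6 (recycled) and from the doubly brominated by-product, the three differing by one amino group each.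

Step 5
Reactants: 8 2,6-dibromo-4-methoxy-3-(2,3,4-tribromo-6-methoxyphenoxy)aniline
Product: 10 1,2,3-tribromo-4-(2,4-dibromo-6-methoxyphenoxy)-5-methoxybenzene, via diazonium hydrogensulfate 9 (not isolated)
Conditions: NaNO2, conc. H2SO4-AcOH, 0-5 °C; then 50% aq H3PO2, 0 °C to rt
Reagents that add atoms: none
Why: Diazotisation with nitrosylsulfuric acid followed by hydrodediazoniation with H3PO2 is the classical reductive deamination of 2,6-dibromoanilines (2,4,6-tribromoaniline to 1,3,5-tribromobenzene being the textbook case), and the aryl radical on the chain path sits meta to the ether bridge, so it cannot cyclise onto ring B.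

Step 6
Reactants: 10 1,2,3-tribromo-4-(2,4-dibromo-6-methoxyphenoxy)-5-methoxybenzene
Product: 12 3,5-dibromo-2-(2,3,4-tribromo-6-hydroxyphenoxy)phenol, via bis(dibromoboryl) ether 11 (not isolated)
Conditions: BBr3 (6 equiv), CH2Cl2, -78 °C to rt; then H2O
Reagents that add atoms: none
Why: Lewis acid-mediated cleavage of aryl methyl ethers with BBr3: boron binds each methoxy oxygen and bromide attacks the methyl carbon, which the diaryl ether oxygen, flanked only by sp2 carbons, cannot offer, and the aryloxyboranes 11 are hydrolysed on work-up without touching the five aryl bromides.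

**Compound list**

1 | 2-methoxy-5-nitrophenol | COc1ccc(cc1O)[N+](=O)[O-] | starting material
2 | 2-iodo-1-methoxy-4-nitrobenzene (2-iodo-4-nitroanisole) | COc1ccc(cc1I)[N+](=O)[O-] | starting material
3 | 1,1'-oxybis(2-methoxy-5-nitrobenzene) | COc1ccc(cc1Oc1cc(ccc1OC)[N+](=O)[O-])[N+](=O)[O-] | intermediate
4 | 3,3'-oxybis(4-methoxyaniline) | COc1ccc(N)cc1Oc1cc(N)ccc1OC | intermediate
5 | bromine | BrBr | starting material
6 | 3,3'-oxybis(2,6-dibromo-4-methoxyaniline) | COc1cc(Br)c(N)c(Br)c1Oc1c(Br)c(N)c(Br)cc1OC | intermediate
7 | 3-(3-amino-2,4-dibromo-6-methoxyphenoxy)-2,6-dibromo-4-methoxybenzenediazonium bromide (not isolated) | COc1cc(Br)c([N+]#N)c(Br)c1Oc1c(Br)c(N)c(Br)cc1OC.[Br-] | intermediate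
8 | 2,6-dibromo-4-methoxy-3-(2,3,4-tribromo-6-methoxyphenoxy)aniline | COc1cc(Br)c(N)c(Br)c1Oc1c(Br)c(Br)c(Br)cc1OC | intermediate
9 | 2,6-dibromo-4-methoxy-3-(2,3,4-tribromo-6-methoxyphenoxy)benzenediazonium hydrogensulfate (not isolated) | COc1cc(Br)c([N+]#N)c(Br)c1Oc1c(Br)c(Br)c(Br)cc1OC.OS(=O)(=O)[O-] | intermediate
10 | 1,2,3-tribromo-4-(2,4-dibromo-6-methoxyphenoxy)-5-methoxybenzene | COc1cc(Br)cc(Br)c1Oc1c(Br)c(Br)c(Br)cc1OC | intermediate
11 | dibromo[3,5-dibromo-2-(2,3,4-tribromo-6-(dibromoboryloxy)phenoxy)phenoxy]borane, the bis(dibromoboryl) ether of the target (not isolated) | BrB(Br)Oc1cc(Br)cc(Br)c1Oc1c(OB(Br)Br)cc(Br)c(Br)c1Br | intermediate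
12 | 3,5-dibromo-2-(2,3,4-tribromo-6-hydroxyphenoxy)phenol | Oc1cc(Br)cc(Br)c1Oc1c(O)cc(Br)c(Br)c1Br | target

**Step count and risks**

Total step count: 6. Longest linear sequence: 6 steps (from 1 and 2 to 12).

Steps most likely to fail:

Step 4. Partial diazotisation of a symmetric diamine may go astray in two ways. The diazonium ion can couple with amine that is still free and give triazenes. The statistical spread over unreacted, singly and doubly converted material can also leave too little of the mono-amine. Fallback, from 6 to 12: both amines are treated alike and the fifth bromine is brought in by phenol-directed substitution instead.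
- Bis-diazotisation of 6 (NaNO2, H2SO4-AcOH, 0 °C) gives the bis(diazonium) bis(hydrogensulfate) F1 (not isolated), which H3PO2 reduces to 1,1'-oxybis(2,4-dibromo-6-methoxybenzene) F2.
- BBr3 in CH2Cl2 converts F2, through the bis(dibromoboryl) ether F3 (not isolated), into 2,2'-oxybis(3,5-dibromophenol) F4.
- One equivalent of Br2 in AcOH at low temperature should then enter para to one hydroxyl and give 12.
- This return is less secure than the main line: the free ortho carbon may compete, and mono- and di-bromination have to be separated.

Step 1. The nitrophenoxide of 1 is a weak, ortho-substituted nucleophile, so the copper-catalysed coupling may be slow and lose 2 to hydrodehalogenation or homocoupling. Fallback, from 2 to 3: the nucleophile is changed and the second nitrogen is introduced by nitration.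
- 2 is coupled under the same type of Ullmann conditions with the electron-rich, commercially available 2-methoxyphenol (guaiacol) to give 1-methoxy-2-(2-methoxyphenoxy)-4-nitrobenzene F5.
- Nitration (HNO3, AcOH, 0-10 °C) should then take place on the ring that is not yet nitrated, para to its methoxy group, because the oxygen that bridges to a nitroarene is the weaker donor. This gives 3.

Step 3. Driving four brominations to completion on one molecule may fail through oxidation of the two electron-rich aminoanisole rings by bromine. It may also stall at the crowded carbons between nitrogen and the ether oxygen, which would leave mixtures of tri-, tetra- and pentabromides. Fallback, from 3 to 8: the rings are brominated one at a time while the other ring is kept electron-poor.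
- One nitro group of 3 is reduced with limiting NaSH in aqueous ethanol (Zinin reduction) to 4-methoxy-3-(2-methoxy-5-nitrophenoxy)aniline F6, which is removed from unreacted 3 by extraction into dilute acid.
- Br2 (2 equiv), NaOAc, AcOH gives 2,6-dibromo-4-methoxy-3-(2-methoxy-5-nitrophenoxy)aniline F7.
- tBuONO and CuBr2 in MeCN convert F7, through the diazonium bromide F8 (not isolated), into 1,2,3-tribromo-5-methoxy-4-(2-methoxy-5-nitrophenoxy)benzene F9.
- Fe powder and NH4Cl in aqueous ethanol reduce the nitro group without touching the C-Br bonds and give 4-methoxy-3-(2,3,4-tribromo-6-methoxyphenoxy)aniline F10.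
- Br2 (2 equiv), NaOAc, AcOH then returns to the route at 8.
- This path also replaces the statistical Sandmeyer step by a partial reduction whose products separate by acid extraction.

Further compounds
F1 | step 4 | 3,3'-oxybis(2,6-dibromo-4-methoxybenzenediazonium) bis(hydrogensulfate) (not isolated) | COc1cc(Br)c([N+]#N)c(Br)c1Oc1c(Br)c([N+]#N)c(Br)cc1OC.OS(=O)(=O)[O-].OS(=O)(=O)[O-]
F2 | step 4 | 1,1'-oxybis(2,4-dibromo-6-methoxybenzene) | COc1cc(Br)cc(Br)c1Oc1c(Br)cc(Br)cc1OC
F3 | step 4 | bis(dibromoboryl) ether of 2,2'-oxybis(3,5-dibromophenol) (not isolated) | BrB(Br)Oc1cc(Br)cc(Br)c1Oc1c(Br)cc(Br)cc1OB(Br)Br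
F4 | step 4 | 2,2'-oxybis(3,5-dibromophenol) | Oc1cc(Br)cc(Br)c1Oc1c(Br)cc(Br)cc1O
F5 | step 1 | 1-methoxy-2-(2-methoxyphenoxy)-4-nitrobenzene | COc1ccccc1Oc1cc(ccc1OC)[N+](=O)[O-]
F6 | step 3 | 4-methoxy-3-(2-methoxy-5-nitrophenoxy)aniline | COc1ccc(N)cc1Oc1cc(ccc1OC)[N+](=O)[O-]
F7 | step 3 | 2,6-dibromo-4-methoxy-3-(2-methoxy-5-nitrophenoxy)aniline | COc1cc(Br)c(N)c(Br)c1Oc1cc(ccc1OC)[N+](=O)[O-]
F8 | step 3 | 2,6-dibromo-4-methoxy-3-(2-methoxy-5-nitrophenoxy)benzenediazonium bromide (not isolated) | COc1cc(Br)c([N+]#N)c(Br)c1Oc1cc(ccc1OC)[N+](=O)[O-].[Br-]
F9 | step 3 | 1,2,3-tribromo-5-methoxy-4-(2-methoxy-5-nitrophenoxy)benzene | COc1cc(Br)c(Br)c(Br)c1Oc1cc(ccc1OC)[N+](=O)[O-]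
F10 | step 3 | 4-methoxy-3-(2,3,4-tribromo-6-methoxyphenoxy)aniline | COc1ccc(N)cc1Oc1c(Br)c(Br)c(Br)cc1OC
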